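**Remark on the chemistry:** the target has no stereocentre and no other stereogenic element, so the SMILES describes one achiral compound and no step has to control configuration. Compounds 1, 2 and 4 are taken as commercial.

## Retrosynthetic overview

- Target 8 ⇐ 6: the 4-oxobutanoic acid chain is traced back to an intact pyrrolidine-2,5-dione ring (opened by hydroxide) and the C5–OH of the arene to a formyl group (Dakin oxidation), both in one flask.
- 6 ⇐ 3 + formaldehyde + succinimide: the benzylic carbon C7 is cut on both sides, so C1(aryl)–C7 and C7–N form together in a three-component amidoalkylation. C1 is para to the C4–OH and meta to the formyl group (the later C5–OH), so both groups direct to it.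
- 3 ⇐ 1: ortho-formylation of 2,3-dibromophenol; the two vicinal bromines (C2, C3 of the target) are bought in place.
- Rings: the benzene ring is bought and no ring is formed; the imide ring is carried in as the N/C4 unit and opened in the last step.

Key step: step 2

## Route

Step 1
Reactants: 1 2,3-dibromophenol; 2 paraformaldehyde
Product: 3 3,4-dibromo-2-hydroxybenzaldehyde
Conditions: MgCl2 (2 equiv), Et3N (2 equiv), (CH2O)n (3 equiv), THF, reflux; then 1 M HCl
Reagents that add atoms: none
Why: Magnesium-mediated ortho-formylation (Casnati–Skattebøl type), in which the magnesium phenoxide of 1 delivers formaldehyde through a chelate to C6, the only free ortho position, and a second formaldehyde oxidises the benzylic alkoxide by hydride transfer, as is established for 2-bromophenol.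

Step 2
Reactants: 3 3,4-dibromo-2-hydroxybenzaldehyde; 4 succinimide; 2 paraformaldehyde
Product: 6 1-[(2,3-dibromo-5-formyl-4-hydroxyphenyl)methyl]pyrrolidine-2,5-dione, via N-(hydroxymethyl)succinimide 5 (not isolated)
Conditions: 4 (1.3 equiv), (CH2O)n (1.1 equiv), conc. H2SO4, 0 °C → rt, 30 min; then 3, rt → 40 °C; poured on ice
Reagents that add atoms: none
Why: Tscherniak–Einhorn amidoalkylation run as a three-component reaction: 4 and formaldehyde condense in the acid to 5, which ionises to the N,N-diacyliminium ion, and this cation substitutes the arene of 3 at C5 by SEAr, so that the C(aryl)–CH2 and the CH2–N bond of the target are both made in one flask. The closest known reaction type is the amidomethylation of phenols, nitrophenols and hydroxybenzoic acids with N-hydroxymethyl imides in concentrated sulfuric acid. No ring is closed and no stereocentre is formed. The step needs site selectivity for C5 over C6 and must stop after one substitution: C5 is para to the OH and meta to the formyl group, so both substituents direct to it, whereas C6 is meta to the OH and ortho to the formyl group, and after the reaction no activated C–H is left. The competing process is the linking of two arenes by free formaldehyde to a diarylmethane, which premixing the excess imide with the formaldehyde and the low nucleophilicity of the ring should hold back.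

Step 3
Reactants: 6 1-[(2,3-dibromo-5-formyl-4-hydroxyphenyl)methyl]pyrrolidine-2,5-dione
Product: 8 4-{[(2,3-dibromo-4,5-dihydroxyphenyl)methyl]amino}-4-oxobutanoic acid, via formyl succinamic acid 7 (not isolated)
Conditions: LiOH (4 equiv), degassed THF/H2O 1:1, 0 °C, 30 min; then 30% aq. H2O2 (1.2 equiv), 0 °C → rt, N2; Na2S2O3, then 1 M HCl to pH 2, 0 °C
Reagents that add atoms: lithium hydroxide [Li+].[OH-]; hydrogen peroxide OO
Why: Hydroxide opens the symmetrical imide at either carbonyl to the same succinamate far faster than it attacks the secondary amide so formed, and the Dakin oxidation of the ortho-hydroxybenzaldehyde phenoxide with hydroperoxide then turns the formyl group into the second phenolic OH by aryl migration and loss of formate, the peroxide being added only after the imide is consumed so that no peracid can form.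

## Compound list

1 | 2,3-dibromophenol | Oc1cccc(Br)c1Br | starting material
2 | paraformaldehyde (SMILES of the monomer, formaldehyde) | C=O | starting material
3 | 3,4-dibromo-2-hydroxybenzaldehyde | O=Cc1ccc(Br)c(Br)c1O | intermediate
4 | succinimide (pyrrolidine-2,5-dione) | O=C1CCC(=O)N1 | starting material
5 | N-(hydroxymethyl)succinimide (1-(hydroxymethyl)pyrrolidine-2,5-dione) | O=C1CCC(=O)N1CO | intermediate
6 | 1-[(2,3-dibromo-5-formyl-4-hydroxyphenyl)methyl]pyrrolidine-2,5-dione | O=Cc1cc(CN2C(=O)CCC2=O)c(Br)c(Br)c1O | intermediate
7 | 4-{[(2,3-dibromo-5-formyl-4-hydroxyphenyl)methyl]amino}-4-oxobutanoic acid | O=C(O)CCC(=O)NCc1cc(C=O)c(O)c(Br)c1Br | intermediate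
8 | 4-{[(2,3-dibromo-4,5-dihydroxyphenyl)methyl]amino}-4-oxobutanoic acid | O=C(O)CCC(=O)NCc1cc(O)c(O)c(Br)c1Br | target

## Step count and risks

Total step count: 3. Longest linear sequence: 3.

**Steps most likely to fail**

1. Step 2 (key step). The substitution may stall because the ring carries two bromines and a formyl group that is protonated in the acid, or free formaldehyde may join two molecules of 3 to a diarylmethane. The fallback sets out from 1 and comes back at 6, and it makes the benzylic bond on the more nucleophilic phenol before the formyl group is present. Compound 1 is treated with 4 and 2 in methanesulfonic acid at rt, which should give 1-[(2,3-dibromo-4-hydroxyphenyl)methyl]pyrrolidine-2,5-dione F1 by substitution para to the OH; any ortho isomer would be removed by crystallisation. F1 is then formylated at its only free ortho position with MgCl2, Et3N and paraformaldehyde in THF at reflux, which should give 6. This variant gives up the cooperative directing effect of the formyl group and relies on the para preference of the phenol alone.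

2. Step 3. The electron-rich catecholate may be oxidised further by alkaline peroxide, with quinone formation or ring cleavage, before the work-up. The fallback sets out from 6 and comes back at 8, and it keeps oxidant and base apart. Compound 6 is oxidised with mCPBA in CH2Cl2 at 0 °C → rt (Baeyer–Villiger oxidation with aryl migration) to 3,4-dibromo-5-[(2,5-dioxopyrrolidin-1-yl)methyl]-2-hydroxyphenyl formate F2, and the peracid is removed by a sulfite wash. F2 is then treated with LiOH in degassed THF/H2O at 0 °C in the presence of Na2S2O4, which should cleave the formate and open the imide in one operation; acidification gives 8.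

3. Step 1. Formylation of the electron-poor, ortho-brominated magnesium phenoxide may stay incomplete, and long heating may lead to methoxymethylated by-products. The fallback sets out from 1 and comes back at 3, and it forms the ortho C–C bond by a sigmatropic rearrangement. Compound 1 is O-allylated with allyl bromide and K2CO3 in acetone to 1-(allyloxy)-2,3-dibromobenzene F3. Heating F3 in N,N-diethylaniline at 190 °C should give 6-allyl-2,3-dibromophenol F4 by aromatic Claisen rearrangement to the only free ortho position. Isomerisation with catalytic RuHCl(CO)(PPh3)3 in toluene at 80 °C should give 2,3-dibromo-6-[(E)-prop-1-en-1-yl]phenol F5. Oxidative cleavage of F5 with catalytic OsO4 and NaIO4 (2,6-lutidine, dioxane/H2O) should give 3.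

## Further compounds

F1 | step 2 | 1-[(2,3-dibromo-4-hydroxyphenyl)methyl]pyrrolidine-2,5-dione | O=C1CCC(=O)N1Cc1ccc(O)c(Br)c1Br
F2 | step 3 | 3,4-dibromo-5-[(2,5-dioxopyrrolidin-1-yl)methyl]-2-hydroxyphenyl formate | O=COc1cc(CN2C(=O)CCC2=O)c(Br)c(Br)c1O
F3 | step 1 | 1-(allyloxy)-2,3-dibromobenzene | C=CCOc1cccc(Br)c1Br
F4 | step 1 | 6-allyl-2,3-dibromophenol | C=CCc1ccc(Br)c(Br)c1O
F5 | step 1 | 2,3-dibromo-6-[(E)-prop-1-en-1-yl]phenol | C/C=C/c1ccc(Br)c(Br)c1O
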